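Ring A is cut at the C3–C4 bond. The gem-dimethyl quaternary C4, next to the ring-fusion carbon C5, is treated as a masked isopropenyl group: hydrogen-atom transfer from an iron hydride to its CH2 terminus creates the second C4 methyl and a tertiary C4 radical, which adds 6-endo to C3 of a vinyl sulfone held on C10. One operation thus closes ring A, forms C4 and delivers the trans-decalin. The precursor is (S)-carvone carrying methyl and 2-(phenylsulfonyl)allyl on its α′-carbon (future C10). Ring B is afterwards dressed with the side chain and the two hydroxyls, and the sulfone is excised reductively.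

Key step: step 3

Remark: labdane numbering is used for all intermediates (carvone C6 = C10, carvone C1 = C9, isopropenyl carbon = C4); the target is an ent-labdane, which is why (S)-carvone is the chiral source.

Step 1
Reactants: 1 (S)-(+)-carvone
Product: 3 trans-6-methylcarvone [(5S,6R)-2,6-dimethyl-5-(prop-1-en-2-yl)cyclohex-2-en-1-one], via lithium dienolate 2 (not isolated)
Conditions: LiN(i-Pr)2, THF, −78 °C; MeI, −78 → 0 °C
Reagents that add atoms: iodomethane (CI)
Why: Kinetic deprotonation at the α′-carbon gives the cross-conjugated lithium dienolate, whose methylation (enolate alkylation) should occur mainly anti to the neighbouring isopropenyl group, although this centre is re-set in step 2 so that both epimers can be carried on.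

Step 2
Reactants: 3 trans-6-methylcarvone
Product: 5 (5R,6R)-2,6-dimethyl-6-[2-(phenylsulfonyl)prop-2-en-1-yl]-5-(prop-1-en-2-yl)cyclohex-2-en-1-one (sulfonylallyl chain trans and methyl cis to isopropenyl), via lithium enolate 4 (not isolated)
Conditions: LiN(i-Pr)2, THF, −78 °C; CH2=C(SO2Ph)CH2SO2Ph, −78 → −20 °C
Reagents that add atoms: 2,3-bis(phenylsulfonyl)prop-1-ene (C=C(CS(=O)(=O)c1ccccc1)S(=O)(=O)c1ccccc1)
Why: The tetrasubstituted enolate should attack the allylic bis-sulfone in an SN2′ addition–elimination with loss of benzenesulfinate, the electrophile entering anti to the adjacent isopropenyl group, so that the new quaternary centre (future C10) is set as in the familiar sequential α′-dialkylation of carvone.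

Step 3
Reactants: 5 dialkylated carvone bearing the vinyl sulfone
Product: 6 trans-fused bicyclic enone sulfone (labdane numbering: 9-oxo, 7-ene, 4,4,8,10-tetramethyl, 2-phenylsulfonyl as a C2 epimer mixture, H-5 anti to the C10 methyl)
Conditions: Fe(acac)3, PhSiH3, EtOH/HOCH2CH2OH, 60 °C
Reagents that add atoms: none
Why: Fe(acac)3/PhSiH3 generates an iron hydride that transfers a hydrogen atom to the CH2 terminus of the electron-rich isopropenyl group (that carbon becomes the second methyl on C4), the tertiary C4 radical adds to the unsubstituted terminus C3 of the vinyl sulfone, and the resulting α-sulfonyl radical at C2 is reduced and protonated. The closest known reaction type is the MHAT-initiated reductive olefin coupling (a Giese-type radical conjugate addition), run here intramolecularly. Ring A is closed in the 6-endo-trig mode through a chair-like arrangement. C4 is not stereogenic, the ring fusion is trans because the C5 and C10 appendages were placed trans in steps 1 and 2, and the new C2 centre is uncontrolled but is deleted in step 8. The step needs hydrogen-atom transfer to the 1,1-disubstituted alkene in preference to the enone and the vinyl sulfone, which polarity matching secures, and 6-endo rather than 5-exo closure, which the sulfonyl group on C2 secures by blocking that carbon and stabilising the adduct radical.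

Step 4
Reactants: 6 bicyclic enone sulfone
Product: 8 C9 tertiary allylic methyl carbonate carrying the 2-(2-methyl-1,3-dioxolan-2-yl)ethyl chain on the face opposite the C10 methyl, via dichlorocerium alkoxide 7 (not isolated)
Conditions: BrMgCH2CH2C(OCH2CH2O)CH3 (from the bromide and Mg), CeCl3, THF, −78 °C; ClCO2Me, −78 °C → rt
Reagents that add atoms: 2-(2-bromoethyl)-2-methyl-1,3-dioxolane (CC1(CCBr)OCCO1); methyl chloroformate (COC(=O)Cl)
Why: The organocerium reagent should add 1,2 to the hindered, non-enolisable enone carbonyl from the face opposite the axial C10 methyl (carbonyl addition under substrate control; this C9 centre is erased in step 6), and the alkoxide is acylated in the flask so that the tertiary oxygen becomes a leaving group.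

Step 5
Reactants: 8 tertiary allylic carbonate
Product: 9 γ-carbonate enone (6-oxo, 7-ene, C9 carbonate)
Conditions: Rh2(cap)4 (dirhodium tetracaprolactamate, cat.), t-BuOOH, K2CO3, CH2Cl2, rt
Reagents that add atoms: tert-butyl hydroperoxide (CC(C)(C)OO)
Why: Dirhodium-caprolactamate-catalysed allylic C–H oxidation should convert the ring methylene next to the CH terminus of the trisubstituted alkene (C6) into the carbonyl, the regiochemistry usual for trisubstituted cyclohexenes, and no stereocentre is formed.

Step 6
Reactants: 9 γ-carbonate enone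
Product: 11 conjugated 7-en-6-one with H-9 anti to the C10 methyl, via deconjugated 8(9)-enone 10 (not isolated)
Conditions: Zn, AcOH/THF, rt; DBU, CH2Cl2, rt
Reagents that add atoms: none
Why: Zinc reduction of the vinylogous α-acyloxy ketone should expel the C9 carbonate to give a zinc dienolate that protonates at C7, and DBU then moves the double bond into conjugation by γ-protonation at C9 from the face opposite the axial C10 methyl, which is also the thermodynamically preferred equatorial placement of the side chain.

Step 7
Reactants: 11 conjugated enone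
Product: 12 7,8-epoxy-6-ketone (epoxide oxygen anti to the C10 methyl)
Conditions: 30% H2O2, NaOH, MeOH, 0 °C → rt
Reagents that add atoms: hydrogen peroxide (OO)
Why: Weitz–Scheffer nucleophilic epoxidation of the β,β-disubstituted enone should deliver hydroperoxide to C8 from the face opposite the syn-axial C10 methyl, fixing the C8–O bond (and C7) on that face.

Step 8
Reactants: 12 epoxy ketone
Product: 14 6,8-diol with the side-chain ketone still as its dioxolane, via sulfone-free hydroxy ketone 13 (not isolated)
Conditions: Li, NH3(l)/THF, −78 °C; MeOH, −78 → −33 °C; NH4Cl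
Reagents that add atoms: none
Why: Dissolving-metal reduction should cleave the C7–O bond of the α,β-epoxy ketone (leaving the C8–O stereocentre untouched), remove the sulfone by C–S reduction and, once methanol is added, reduce the hindered C6 ketone under thermodynamic control to the equatorial alcohol, the epimer that avoids three syn-axial methyl groups.

Step 9
Reactants: 14 diol ketal
Product: 15 dihydroxy methyl ketone (6,8-dihydroxy-14,15-dinor-ent-labdan-13-one)
Conditions: PPTS, acetone/H2O, 40 °C
Reagents that add atoms: water (O)
Why: Mild acid-catalysed ketal hydrolysis (transketalisation to acetone) should unmask the methyl ketone without dehydrating the tertiary C8 alcohol or closing the cyclic enol ether.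

Step 10
Reactants: 15 dihydroxy methyl ketone
Product: 16 methyl (5R,6R,8S,9S,10R,13E)-6,8-dihydroxylabd-13-en-15-oate (CNP0289884.1)
Conditions: (MeO)2P(O)CH2CO2Me, NaH, THF, 0 → 50 °C
Reagents that add atoms: trimethyl phosphonoacetate (COC(=O)CP(=O)(OC)OC)
Why: Horner–Wadsworth–Emmons olefination of the methyl ketone should give mainly the E-enoate (larger chain trans to the ester), the minor Z-isomer being removable by chromatography.

Compound list
1 | (S)-(+)-carvone | O=C1C[C@@H](C(C)=C)CC=C1C | starting material
2 | lithium dienolate of 1 (O–Li on C1, C1=C6 and C2=C3 double bonds) | [Li]OC1=C[C@@H](C(C)=C)CC=C1C | intermediate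
3 | trans-6-methylcarvone, (5S,6R) | O=C1[C@H](C)[C@@H](C(C)=C)CC=C1C | intermediate
4 | lithium enolate of 3 (tetrasubstituted C1=C6) | [Li]OC1=C(C)[C@@H](C(C)=C)CC=C1C | intermediate
5 | (5R,6R)-2,6-dimethyl-6-[2-(phenylsulfonyl)prop-2-en-1-yl]-5-(prop-1-en-2-yl)cyclohex-2-en-1-one | O=C1[C@](C)(CC(=C)S(=O)(=O)c2ccccc2)[C@@H](C(C)=C)CC=C1C | intermediate
6 | trans-fused bicyclic enone sulfone (9-oxo, 7-ene, 2-SO2Ph, C2 epimers) | O=C1[C@]2(C)CC(S(=O)(=O)c3ccccc3)CC(C)(C)[C@H]2CC=C1C | intermediate
7 | dichlorocerium alkoxide of the C9 tertiary alcohol | Cl[Ce](Cl)O[C@@]1(CCC2(C)OCCO2)[C@]2(C)CC(S(=O)(=O)c3ccccc3)CC(C)(C)[C@H]2CC=C1C | intermediate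
8 | C9 tertiary allylic methyl carbonate | COC(=O)O[C@@]1(CCC2(C)OCCO2)[C@]2(C)CC(S(=O)(=O)c3ccccc3)CC(C)(C)[C@H]2CC=C1C | intermediate
9 | γ-carbonate enone (6-oxo, 7-ene) | COC(=O)O[C@@]1(CCC2(C)OCCO2)[C@]2(C)CC(S(=O)(=O)c3ccccc3)CC(C)(C)[C@H]2C(=O)C=C1C | intermediate
10 | deconjugated 8(9)-en-6-one | CC1(CCC2=C(C)CC(=O)[C@@H]3C(C)(C)CC(S(=O)(=O)c4ccccc4)C[C@@]23C)OCCO1 | intermediate
11 | conjugated 7-en-6-one, 9-H anti to the C10 methyl | CC1(CC[C@H]2[C@]3(C)CC(S(=O)(=O)c4ccccc4)CC(C)(C)[C@H]3C(=O)C=C2C)OCCO1 | intermediate
12 | 7,8-epoxy-6-ketone | CC1(CC[C@H]2[C@]3(C)CC(S(=O)(=O)c4ccccc4)CC(C)(C)[C@H]3C(=O)[C@@H]4O[C@]24C)OCCO1 | intermediate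
13 | sulfone-free 8-hydroxy-6-ketone | CC1(CC[C@H]2[C@]3(C)CCCC(C)(C)[C@H]3C(=O)C[C@]2(C)O)OCCO1 | intermediate
14 | 6,8-diol, side-chain dioxolane | CC1(CC[C@H]2[C@]3(C)CCCC(C)(C)[C@H]3[C@H](O)C[C@]2(C)O)OCCO1 | intermediate
15 | 6,8-dihydroxy-14,15-dinor-ent-labdan-13-one | CC(=O)CC[C@H]1[C@]2(C)CCCC(C)(C)[C@H]2[C@H](O)C[C@]1(C)O | intermediate
16 | methyl (5R,6R,8S,9S,10R,13E)-6,8-dihydroxylabd-13-en-15-oate | COC(=O)/C=C(\C)CC[C@H]1[C@]2(C)CCCC(C)(C)[C@H]2[C@H](O)C[C@]1(C)O | target

Total step count: 10. Longest linear sequence: 10 steps from (S)-carvone.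

Steps most likely to fail

Step 5. Hydrogen abstraction may occur at the wrong allylic site (the C8 methyl), or the tertiary allylic carbonate may ionise under the oxidising conditions. The fallback brings in the C6 oxygen by cycloaddition instead of C–H oxidation and sets out from 6. γ-Deprotonation and O-triflation (KN(SiMe3)2, PhNTf2) would give the dienyl triflate F1. Suzuki–Miyaura B-alkyl coupling with the 9-BBN adduct of 2-methyl-2-vinyl-1,3-dioxolane (Pd(dppf)Cl2, Cs2CO3) would give the homoannular diene F2. Singlet oxygen (O2, tetraphenylporphyrin, light; [4+2] on the face opposite the C10 methyl) would give the endoperoxide F3. Et3N (Kornblum–DeLaMare rearrangement) would give the γ-hydroxy enone F4, and acylation (LiN(SiMe3)2, ClCO2Me) the carbonate F5, which is the C9 epimer of 9. Because step 6 erases C9, its conditions should convert F5 into 11, where the route is rejoined.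

Step 6. The C–O cleavage may be incomplete, the enone may be over-reduced, or the dioxolane may be lost in acid. The fallback sets out from 9 and replaces the dissolving metal by hydrogenolysis of the allylic carbonate through a π-allyl complex (Pd(PPh3)4, HCO2H/Et3N, THF; zerovalent palladium ionises the carbonate and formate supplies hydride). The same DBU equilibration follows, and the route is rejoined at 11 without any new isolated compound.

Step 8. The C8 alkoxide may fragment by retro-aldol once the ketone is regenerated, or one of the three reductions may stay incomplete. The fallback sets out from 12, separates the events and masks the aldol oxygen. Epoxide opening with PhSeNa, made from (PhSe)2 and NaBH4 in EtOH, would give the hydroxy ketone F6 with the sulfone still in place. Silylation (Me3Si-imidazole) would give the silyl ether F7. Li/NH3–MeOH followed by K2CO3/MeOH desilylation would return the material at 14.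

Further compounds
F1 | step 5 | dienyl triflate (9-triflyloxy-6,8-diene) | CC1=C(OS(=O)(=O)C(F)(F)F)[C@]2(C)CC(S(=O)(=O)c3ccccc3)CC(C)(C)[C@H]2C=C1
F2 | step 5 | homoannular 6,8-diene carrying the dioxolane side chain on C9 | CC1(CCC2=C(C)C=C[C@@H]3C(C)(C)CC(S(=O)(=O)c4ccccc4)C[C@@]23C)OCCO1
F3 | step 5 | 6,9-endoperoxide (peroxide bridge anti to the C10 methyl) | CC1(CC[C@@]2(OO[C@@H]3C=C2C)[C@]4(C)CC(S(=O)(=O)c5ccccc5)CC(C)(C)[C@@H]34)OCCO1
F4 | step 5 | γ-hydroxy enone (free C9 alcohol, C9-epimeric series) | CC1(CC[C@@]2(O)[C@]3(C)CC(S(=O)(=O)c4ccccc4)CC(C)(C)[C@H]3C(=O)C=C2C)OCCO1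
F5 | step 5 | C9 epimer of carbonate 9 | CC1(CC[C@@]2(OC(=O)OC)[C@]3(C)CC(S(=O)(=O)c4ccccc4)CC(C)(C)[C@H]3C(=O)C=C2C)OCCO1
F0 | step 6 | none | none
F6 | step 8 | 8-hydroxy-6-ketone with the sulfone retained | CC1(CC[C@H]2[C@]3(C)CC(S(=O)(=O)c4ccccc4)CC(C)(C)[C@H]3C(=O)C[C@]2(C)O)OCCO1
F7 | step 8 | C8 trimethylsilyl ether of F6 | CC1(CC[C@H]2[C@]3(C)CC(S(=O)(=O)c4ccccc4)CC(C)(C)[C@H]3C(=O)C[C@]2(C)O[Si](C)(C)C)OCCO1
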